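The route rests on cutting the exocyclic bond between the quaternary peroxy carbon C6 of the 1,2-dioxane ring and the side-chain CH2 that lies β to the enone carbonyl. C6 is bound to ring oxygen O1, so a 6-methoxy peroxyketal can ionise to a cyclic peroxycarbenium ion; the ketone is 1,4 to C6, so its β-carbon can arrive as a homoenolate stored in a strained 1-siloxycyclopropane. One Lewis-acid step opens the cyclopropane, joins the two halves and sets C6 by axial attack on the half-chair whose C3 side chain is equatorial. The precursor pair is a peroxyketal ester and a siloxycyclopropane that carries the enone methylene masked as CH2OTs.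

Key step: step 15

Remark: the ketal carbon C6 in 8–12 and the CH(CH2O–) carbon in 15–21 are stereo-mixtures and are left unassigned, because both centres are erased later (ionisation in step 15, elimination in step 16). Compounds 1, 3 and 13 are taken as catalogue compounds.

**Peroxyketal fragment**

Step 1
Reactants: 1 4-methylpent-4-en-1-ol
Product: 2 4-methylpent-4-enal
Conditions: (COCl)2, DMSO, CH2Cl2, −78 °C; Et3N
Reagents that add atoms: none
Why: Swern oxidation should stop cleanly at the aldehyde and leave the 1,1-disubstituted alkene untouched.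

Step 2
Reactants: 2 4-methylpent-4-enal; 3 (4S)-4-benzyl-3-propanoyl-1,3-oxazolidin-2-one
Product: 4 (4S)-4-benzyl-3-[(2S,3R)-3-hydroxy-2,6-dimethylhept-6-enoyl]-1,3-oxazolidin-2-one
Conditions: 3, Bu2BOTf, iPr2NEt, CH2Cl2, 0 °C; 2, −78 to 0 °C; H2O2, MeOH, pH 7 buffer
Reagents that add atoms: none
Why: Evans syn aldol reaction; the Z-boron enolate reacts through a Zimmerman–Traxler chair and the (S)-benzyl auxiliary should deliver the (2S,3R) adduct, which fixes C2 of the target and gives the C3 carbinol in the configuration that step 6 inverts.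

Step 3
Reactants: 4 aldol adduct
Product: 5 (2R,3R)-2,6-dimethylhept-6-ene-1,3-diol
Conditions: LiBH4, MeOH (1 equiv), Et2O, 0 °C
Reagents that add atoms: none
Why: Reductive cleavage of the N-acyl oxazolidinone removes the carbonyl whose acidic α-hydrogen would cause E1cB loss of the C3 leaving group in step 6; no stereocentre is touched.

Step 4
Reactants: 5 diol
Product: 7 (2R,3R)-1-[(tert-butyldimethylsilyl)oxy]-2,6-dimethylhept-6-en-3-yl methanesulfonate, via silyl ether 6 (not isolated)
Conditions: TBSCl, Et3N, DMAP (cat.), CH2Cl2, 0 °C; then MsCl, Et3N, 0 °C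
Reagents that add atoms: tert-butyldimethylsilyl chloride CC(C)(C)[Si](C)(C)Cl; methanesulfonyl chloride CS(=O)(=O)Cl
Why: Primary-selective silylation followed by mesylation of the remaining secondary alcohol (O–S bond formation, retention at C3) should give the leaving group in one flask.

Step 5
Reactants: 7 mesylate
Product: 8 (2R,3R,6RS)-1-[(tert-butyldimethylsilyl)oxy]-6-hydroperoxy-6-methoxy-2-methylheptan-3-yl methanesulfonate
Conditions: O3, CH2Cl2/MeOH, −78 °C; N2 purge, no reductive work-up
Reagents that add atoms: ozone [O-][O+]=O; methanol CO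
Why: Ozonolysis of a 1,1-disubstituted alkene in methanol; the Criegee ketone oxide forms on the disubstituted carbon and is trapped by methanol as the hydroperoxy ketal.

Step 6
Reactants: 8 hydroperoxy ketal
Product: 9 tert-butyl{(2R)-2-[(3S,6RS)-6-methoxy-6-methyl-1,2-dioxan-3-yl]propoxy}dimethylsilane
Conditions: KOtBu, 18-crown-6, THF, 0 °C
Reagents that add atoms: none
Why: Intramolecular alkylation of the hydroperoxide anion (6-exo-tet SN2 at the secondary mesylate) should close the 1,2-dioxane with inversion and so set C3 as S.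

Step 7
Reactants: 9 silyl ether
Product: 10 (2R)-2-[(3S,6RS)-6-methoxy-6-methyl-1,2-dioxan-3-yl]propan-1-ol
Conditions: TBAF, AcOH, THF, 0 °C to rt
Reagents that add atoms: none
Why: Fluoride desilylation, buffered with acetic acid so that neither the base-sensitive C3–H peroxide nor the acid-sensitive peroxyketal is exposed.

Step 8
Reactants: 10 alcohol
Product: 11 (2S)-2-[(3S,6RS)-6-methoxy-6-methyl-1,2-dioxan-3-yl]propanoic acid
Conditions: TEMPO (cat.), PhI(OAc)2, MeCN/pH 7 buffer, rt
Reagents that add atoms: water O
Why: Oxoammonium (TEMPO/PhI(OAc)2) oxidation of the primary alcohol through the aldehyde hydrate is metal-free and near neutral, so the O–O bond, the ketal and the α-stereocentre should survive.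

Step 9
Reactants: 11 acid (used directly)
Product: 12 methyl (2S)-2-[(3S,6RS)-6-methoxy-6-methyl-1,2-dioxan-3-yl]propanoate
Conditions: TMSCHN2, PhMe/MeOH, 0 °C
Reagents that add atoms: trimethylsilyldiazomethane C[Si](C)(C)C=[N+]=[N-]
Why: Diazoalkane O-methylation of the carboxylic acid is neutral and cannot epimerise C2 or open the ring.

**Siloxycyclopropane fragment**

Step 10
Reactants: 13 methyl 6-oxoheptanoate
Product: 14 methyl 6-hydroxy-6-methylheptanoate
Conditions: MeMgBr (1.05 equiv), THF, −78 °C
Reagents that add atoms: methylmagnesium bromide C[Mg]Br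
Why: Grignard addition is chemoselective for the ketone over the ester at low temperature and creates the tertiary carbinol of the tail.

Step 11
Reactants: 14 hydroxy ester
Product: 15 methyl 6-hydroxy-2-(hydroxymethyl)-6-methylheptanoate
Conditions: LDA (2.2 equiv), THF, −78 °C; CH2O (gas), −78 to −20 °C
Reagents that add atoms: formaldehyde C=O
Why: Aldol reaction of the alkoxide–enolate dianion with monomeric formaldehyde installs the carbon that becomes the enone methylene and thereby fixes the regiochemistry of the final enone formation.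

Step 12
Reactants: 15 diol ester
Product: 16 2-(1-hydroxycyclopropyl)-6-methylheptane-1,6-diol
Conditions: EtMgBr (5 equiv), Ti(OiPr)4 (1 equiv), THF, 0 °C to rt
Reagents that add atoms: ethylmagnesium bromide CC[Mg]Br
Why: Kulinkovich cyclopropanation; the titanacyclopropane formed from EtMgBr and Ti(OiPr)4 acts as a 1,2-dicarbanion on the ester, the two hydroxyls being carried as alkoxides.

Step 13
Reactants: 16 triol
Product: 17 6-hydroxy-2-(1-hydroxycyclopropyl)-6-methylheptyl 4-methylbenzenesulfonate
Conditions: TsCl (1.1 equiv), pyridine, CH2Cl2, 0 °C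
Reagents that add atoms: 4-methylbenzenesulfonyl chloride Cc1ccc(cc1)S(=O)(=O)Cl
Why: Tosylation with pyridine (no sulfene pathway) should be selective for the primary hydroxyl over the two tertiary ones and installs the leaving group for the final elimination.

Step 14
Reactants: 17 tosylate
Product: 18 6-methyl-6-[(trimethylsilyl)oxy]-2-{1-[(trimethylsilyl)oxy]cyclopropyl}heptyl 4-methylbenzenesulfonate
Conditions: TMSOTf, Et3N, CH2Cl2, −78 to 0 °C
Reagents that add atoms: trimethylsilyl trifluoromethanesulfonate C[Si](C)(C)OS(=O)(=O)C(F)(F)F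
Why: Silylation of both tertiary hydroxyls gives the siloxycyclopropane homoenolate donor and caps the carbinol so that it can neither trap the cation nor protonate the cyclopropane.

**Union and end game**

Step 15
Reactants: 12 peroxyketal ester; 18 siloxycyclopropane (1.5–2 equiv)
Product: 21 methyl (2S)-2-[(3S,6R)-6-{8-hydroxy-8-methyl-3-oxo-4-[(tosyloxy)methyl]nonyl}-6-methyl-1,2-dioxan-3-yl]propanoate, via peroxycarbenium ion 19 (not isolated), via tertiary TMS ether 20 (not isolated)
Conditions: TiCl4 (1.2 equiv), CH2Cl2, −78 °C; then 1 M HCl/THF, 0 °C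
Reagents that add atoms: none
Why: Proposed new method: TiCl4 ionises the C6–OMe bond of either ketal epimer of 12 to the cyclic peroxycarbenium ion 19, and the strained C–C σ-bond of 18, raised in energy by the geminal silyloxy donor, attacks it by corner (SE2) substitution at an unsubstituted ring CH2, so that the cyclopropane strain (about 27 kcal/mol) is released and the resulting silyloxocarbenium ion collapses to the ketone with loss of Me3SiCl (a homo-Mukaiyama addition). The closest known reactions are the Lewis-acid additions of allylsilanes and silyl enol ethers to peroxycarbenium ions of 3-alkoxy-1,2-dioxanes and -dioxolanes, and the electrophilic ring opening of siloxycyclopropanes in titanium homoenolate chemistry. No ring is closed; the cyclopropane is opened and the dioxane ring is kept. The new quaternary centre C6 is controlled by the ring: in the half-chair cation the C3 side chain sits pseudo-equatorial and the nucleophile enters along the axial trajectory that leads to a chair, which should place the new chain axial and cis to the C3 substituent (6R) and the methyl equatorial. The step needs C-attack at C6 to outrun proton loss from the cation and needs the cyclopropane to be the only nucleophile, which is secured by the absence of any alkene in 18 (a free enone methylene would react first and trigger cyclobutanone ring expansion), by the TMS cap on the tertiary alcohol and by the non-nucleophilic ester and sulfonate groups. The acidic work-up removes the tertiary TMS ether of 20, and 21 is expected as two epimers at the CH(CH2OTs) carbon that converge in step 16.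

Step 16
Reactants: 21 β-tosyloxy ketone
Product: 22 aikupikoxide D, methyl (2S)-2-[(3S,6R)-6-(8-hydroxy-8-methyl-4-methylidene-3-oxononyl)-6-methyl-1,2-dioxan-3-yl]propanoate
Conditions: Et3N, CH2Cl2, 0 °C to rt
Reagents that add atoms: none
Why: E1cB elimination of the β-sulfonyloxy ketone with a mild amine base should give the α-methylene ketone from both epimers, the ketone α-hydrogen being far more acidic than that of the β-peroxy ester, so C2, C3 and the O–O bond are not disturbed.

**Compound list**

1 | 4-methylpent-4-en-1-ol | C=C(C)CCCO | starting material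
2 | 4-methylpent-4-enal | C=C(C)CCC=O | intermediate
3 | (4S)-4-benzyl-3-propanoyl-1,3-oxazolidin-2-one | CCC(=O)N1C(=O)OC[C@@H]1Cc1ccccc1 | starting material
4 | (4S)-4-benzyl-3-[(2S,3R)-3-hydroxy-2,6-dimethylhept-6-enoyl]-1,3-oxazolidin-2-one | C=C(C)CC[C@@H](O)[C@H](C)C(=O)N1C(=O)OC[C@@H]1Cc1ccccc1 | intermediate
5 | (2R,3R)-2,6-dimethylhept-6-ene-1,3-diol | C=C(C)CC[C@@H](O)[C@H](C)CO | intermediate
6 | (2R,3R)-1-[(tert-butyldimethylsilyl)oxy]-2,6-dimethylhept-6-en-3-ol | C=C(C)CC[C@@H](O)[C@H](C)CO[Si](C)(C)C(C)(C)C | intermediate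
7 | (2R,3R)-1-[(tert-butyldimethylsilyl)oxy]-2,6-dimethylhept-6-en-3-yl methanesulfonate | C=C(C)CC[C@@H](OS(C)(=O)=O)[C@H](C)CO[Si](C)(C)C(C)(C)C | intermediate
8 | (2R,3R,6RS)-1-[(tert-butyldimethylsilyl)oxy]-6-hydroperoxy-6-methoxy-2-methylheptan-3-yl methanesulfonate | COC(C)(OO)CC[C@@H](OS(C)(=O)=O)[C@H](C)CO[Si](C)(C)C(C)(C)C | intermediate
9 | tert-butyl{(2R)-2-[(3S,6RS)-6-methoxy-6-methyl-1,2-dioxan-3-yl]propoxy}dimethylsilane | COC1(C)CC[C@@H]([C@H](C)CO[Si](C)(C)C(C)(C)C)OO1 | intermediate
10 | (2R)-2-[(3S,6RS)-6-methoxy-6-methyl-1,2-dioxan-3-yl]propan-1-ol | COC1(C)CC[C@@H]([C@H](C)CO)OO1 | intermediate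
11 | (2S)-2-[(3S,6RS)-6-methoxy-6-methyl-1,2-dioxan-3-yl]propanoic acid | COC1(C)CC[C@@H]([C@H](C)C(=O)O)OO1 | intermediate
12 | methyl (2S)-2-[(3S,6RS)-6-methoxy-6-methyl-1,2-dioxan-3-yl]propanoate | COC1(C)CC[C@@H]([C@H](C)C(=O)OC)OO1 | intermediate
13 | methyl 6-oxoheptanoate | CC(=O)CCCCC(=O)OC | starting material
14 | methyl 6-hydroxy-6-methylheptanoate | CC(C)(O)CCCCC(=O)OC | intermediate
15 | methyl 6-hydroxy-2-(hydroxymethyl)-6-methylheptanoate (racemic) | CC(C)(O)CCCC(CO)C(=O)OC | intermediate
16 | 2-(1-hydroxycyclopropyl)-6-methylheptane-1,6-diol (racemic) | CC(C)(O)CCCC(CO)C1(O)CC1 | intermediate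
17 | 6-hydroxy-2-(1-hydroxycyclopropyl)-6-methylheptyl 4-methylbenzenesulfonate (racemic) | Cc1ccc(cc1)S(=O)(=O)OCC(CCCC(C)(C)O)C1(O)CC1 | intermediate
18 | 6-methyl-6-[(trimethylsilyl)oxy]-2-{1-[(trimethylsilyl)oxy]cyclopropyl}heptyl 4-methylbenzenesulfonate (racemic) | Cc1ccc(cc1)S(=O)(=O)OCC(CCCC(C)(C)O[Si](C)(C)C)C1(O[Si](C)(C)C)CC1 | intermediate
19 | (6S)-6-[(2S)-1-methoxy-1-oxopropan-2-yl]-3-methyl-5,6-dihydro-4H-1,2-dioxin-2-ium (peroxycarbenium ion) | CC1=[O+]O[C@H]([C@H](C)C(=O)OC)CC1 | intermediate
20 | methyl (2S)-2-[(3S,6R)-6-methyl-6-{8-methyl-3-oxo-4-[(tosyloxy)methyl]-8-[(trimethylsilyl)oxy]nonyl}-1,2-dioxan-3-yl]propanoate (two epimers at C4 of the chain) | Cc1ccc(cc1)S(=O)(=O)OCC(CCCC(C)(C)O[Si](C)(C)C)C(=O)CC[C@@]1(C)CC[C@@H]([C@H](C)C(=O)OC)OO1 | intermediate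
21 | methyl (2S)-2-[(3S,6R)-6-{8-hydroxy-8-methyl-3-oxo-4-[(tosyloxy)methyl]nonyl}-6-methyl-1,2-dioxan-3-yl]propanoate (two epimers at C4 of the chain) | Cc1ccc(cc1)S(=O)(=O)OCC(CCCC(C)(C)O)C(=O)CC[C@@]1(C)CC[C@@H]([C@H](C)C(=O)OC)OO1 | intermediate
22 | aikupikoxide D, methyl (2S)-2-[(3S,6R)-6-(8-hydroxy-8-methyl-4-methylidene-3-oxononyl)-6-methyl-1,2-dioxan-3-yl]propanoate | C=C(CCCC(C)(C)O)C(=O)CC[C@@]1(C)CC[C@@H]([C@H](C)C(=O)OC)OO1 | target

**Step count and risks**

Total step count: 16. Longest linear sequence: 11 (steps 1–9, 15, 16).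

Steps most likely to fail:

1. Step 15 (proposed new method). The peroxycarbenium ion may decay by proton loss to an enol peroxide or by Lewis-acid O–O heterolysis, or adventitious acid may open the siloxycyclopropane, faster than the C–C bond forms; facial selectivity at C6 may also be poor. The fallback sets out from 12 and uses only known reaction types. Hosomi–Sakurai allylation of the same cation (allyltrimethylsilane, SnCl4, CH2Cl2, −78 °C), a documented reaction of alkoxy-1,2-dioxanes with the same axial selectivity, should give methyl (2S)-2-[(3S,6R)-6-methyl-6-(prop-2-en-1-yl)-1,2-dioxan-3-yl]propanoate F1. Aldehyde-selective nitrite-modified Wacker oxidation (PdCl2(PhCN)2, CuCl2, AgNO2, O2, tBuOH/MeNO2) should convert the terminal alkene into methyl (2S)-2-[(3S,6R)-6-methyl-6-(3-oxopropyl)-1,2-dioxan-3-yl]propanoate F2. Commercial 6-hydroxy-6-methylheptan-2-one is condensed with trisyl hydrazide to N'-(6-hydroxy-6-methylheptan-2-ylidene)-2,4,6-triisopropylbenzenesulfonohydrazide F3; Shapiro reaction (nBuLi, 3 equiv, then CeCl3) gives the less substituted vinyl metal, which is added to F2 at −78 °C to give the allylic alcohol methyl (2S)-2-[(3S,6S)-6-(3,8-dihydroxy-8-methyl-4-methylidenenonyl)-6-methyl-1,2-dioxan-3-yl]propanoate F4 (C6 arranged in space as in 22). Dess–Martin oxidation of F4 returns to the route at 22.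

2. Step 6. E2 elimination of the β-branched secondary mesylate and base-induced Kornblum–DeLaMare fragmentation of the C3–H peroxide may compete with the 6-exo-tet displacement. The fallback sets out from 5 and replaces the basic sulfonate displacement by an acid-promoted oxetane opening. Mono-tosylation (TsCl, pyridine) gives (2R,3R)-3-hydroxy-2,6-dimethylhept-6-en-1-yl 4-methylbenzenesulfonate F5, and KOtBu closes it to (2R,3R)-3-methyl-2-(3-methylbut-3-en-1-yl)oxetane F6 with retention at the carbinol carbon. Ozonolysis in CH2Cl2/MeOH gives (2R,3R)-2-(3-hydroperoxy-3-methoxybutyl)-3-methyloxetane F7. Lewis-acid-promoted intramolecular opening of the oxetane by the hydroperoxide (TMSOTf cat., CH2Cl2, −78 °C; 6-exo, inversion at the secondary carbon) should give the primary alcohol directly and returns to the route at 10.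

3. Step 11. Gaseous formaldehyde may oligomerise, the dianion may be hydroxymethylated twice, and the adduct may undergo retro-aldol on warming, so conversion may be low. The fallback sets out from 14: Claisen formylation of the dianion (LDA, 2.2 equiv; methyl formate, −78 °C) gives methyl 2-formyl-6-hydroxy-6-methylheptanoate F8, and chemoselective reduction of the aldehyde (NaBH4, MeOH, −20 °C) returns to the route at 15.

Further compounds
F1 | step 15 | methyl (2S)-2-[(3S,6R)-6-methyl-6-(prop-2-en-1-yl)-1,2-dioxan-3-yl]propanoate | C=CC[C@@]1(C)CC[C@@H]([C@H](C)C(=O)OC)OO1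
F2 | step 15 | methyl (2S)-2-[(3S,6R)-6-methyl-6-(3-oxopropyl)-1,2-dioxan-3-yl]propanoate | O=CCC[C@@]1(C)CC[C@@H]([C@H](C)C(=O)OC)OO1
F3 | step 15 | N'-(6-hydroxy-6-methylheptan-2-ylidene)-2,4,6-triisopropylbenzenesulfonohydrazide | CC(CCCC(C)(C)O)=NNS(=O)(=O)c1c(C(C)C)cc(C(C)C)cc1C(C)C
F4 | step 15 | methyl (2S)-2-[(3S,6S)-6-(3,8-dihydroxy-8-methyl-4-methylidenenonyl)-6-methyl-1,2-dioxan-3-yl]propanoate (carbinol epimers) | C=C(CCCC(C)(C)O)C(O)CC[C@@]1(C)CC[C@@H]([C@H](C)C(=O)OC)OO1
F5 | step 6 | (2R,3R)-3-hydroxy-2,6-dimethylhept-6-en-1-yl 4-methylbenzenesulfonate | C=C(C)CC[C@@H](O)[C@H](C)COS(=O)(=O)c1ccc(C)cc1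
F6 | step 6 | (2R,3R)-3-methyl-2-(3-methylbut-3-en-1-yl)oxetane | C=C(C)CC[C@H]1OC[C@H]1C
F7 | step 6 | (2R,3R)-2-(3-hydroperoxy-3-methoxybutyl)-3-methyloxetane | COC(C)(OO)CC[C@H]1OC[C@H]1C
F8 | step 11 | methyl 2-formyl-6-hydroxy-6-methylheptanoate | CC(C)(O)CCCC(C=O)C(=O)OC
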